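## Retrosynthetic overview
1. The butenolide goes on last: C12–C13 by B-alkyl Suzuki coupling of a 9-vinyl octalin with 4-bromobutenolide. C3=O is carried as an enol triflate, and 6-OH comes from the Δ5(10)-6-enone.
2. Ring B is made by a Diels–Alder reaction (C7–C8 and C9–C10) of a ring-A 2-ethoxydiene with tiglaldehyde, followed by DDQ. This sets C8 and C9; the CHO later becomes the vinyl group.
3. The key bond is C5–C6. An acetyl anion equivalent (1-ethoxyvinylzinc, from ethyl vinyl ether) is coupled with one of the two enantiotopic enol triflates of a 2,2-disubstituted cyclohexane-1,3-dione. A carbonyl carbon is joined to a carbonyl carbon, which creates the dissonant C3/C6 pattern and sets quaternary C4.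
4. Ring A is bought as 2-methylcyclohexane-1,3-dione. C19 comes from formaldehyde, and the phloretate ester is installed at the start.
5. Ring order: A (purchased), then B (cycloaddition), then the butenolide (purchased ring, from tetronic acid).

Numbering used in the text (halimane): ring A = C1–C5 and C10; ring B = C5–C10; C11–C16 = side chain and butenolide; C17 = 8-Me; C18 = 4-Me; C19 = 4-CH2O; C20 = 9-Me. The target is 4S,6S,8S,9R.

Assumption: the sense of induction of the chiral catalyst in step 6 is taken from its closest models; if it proves opposite, its equally available mirror image is used. In step 5, whichever of the two equally available ligand enantiomers gives (S)-10 is meant.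

## Route

Step 1
Reactants: 1 2-methylcyclohexane-1,3-dione
Product: 2 2-(hydroxymethyl)-2-methylcyclohexane-1,3-dione
Conditions: 37 % aq HCHO (3 equiv), cat. Et3N, THF–H2O, rt; used crude
Reagents that add atoms: formaldehyde C=O
Why: Aldol (Tollens-type) hydroxymethylation: the acidic 2-alkyl-1,3-dione adds through C2 to formaldehyde and the adduct cannot dehydrate, giving quaternary but still prochiral C4 bearing C19.

Step 2
Reactants: 3 3-(4-hydroxyphenyl)propanoic acid (phloretic acid)
Product: 4 3-(4-acetoxyphenyl)propanoic acid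
Conditions: Ac2O (1.2 equiv), pyridine, 0 °C to rt; H2O quench
Reagents that add atoms: acetic anhydride CC(=O)OC(C)=O
Why: Phenol O-acetylation; the acetate keeps the phenol out of the triflation in step 4 and makes the arene too electron-poor for DDQ in step 6, and any mixed anhydride at the acid is hydrolysed in the quench.

Step 3
Reactants: 2 2-(hydroxymethyl)-2-methylcyclohexane-1,3-dione; 4 3-(4-acetoxyphenyl)propanoic acid
Product: 5 (1-methyl-2,6-dioxocyclohexyl)methyl 3-(4-acetoxyphenyl)propanoate
Conditions: DIC, DMAP (5 mol %), CH2Cl2, 0 °C to rt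
Reagents that add atoms: none
Why: Steglich esterification under almost neutral conditions acylates the primary alcohol faster than it can lose formaldehyde by retro-aldol, and once acylated that pathway is closed for the rest of the route.

Step 4
Reactants: 5 (1-methyl-2,6-dioxocyclohexyl)methyl 3-(4-acetoxyphenyl)propanoate
Product: 6 [1-methyl-2,6-bis(triflyloxy)cyclohexa-2,5-dien-1-yl]methyl 3-(4-acetoxyphenyl)propanoate (achiral)
Conditions: Tf2O (2.4 equiv), 2,6-di-tert-butyl-4-methylpyridine (2.6 equiv), CH2Cl2, 0 °C to reflux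
Reagents that add atoms: trifluoromethanesulfonic anhydride O=S(=O)(OS(=O)(=O)C(F)(F)F)C(F)(F)F
Why: Enol triflate formation with Tf2O and a non-nucleophilic pyridine: each ketone can lose a proton only on the side away from quaternary C4, so a single Cs-symmetric bis(enol triflate) results, and the absence of strong base spares both esters.

Step 5 (key step)
Reactants: 6 bis(enol triflate); 7 ethyl vinyl ether
Product: 10 (S)-[2-(1-ethoxyvinyl)-1-methyl-6-(triflyloxy)cyclohexa-2,5-dien-1-yl]methyl 3-(4-acetoxyphenyl)propanoate, via 1-ethoxyvinyllithium 8 (not isolated), via (1-ethoxyvinyl)zinc chloride 9 (not isolated)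
Conditions: 7 (excess), t-BuLi, THF, −78 to 0 °C; ZnCl2, 0 °C; then 6 (1.0 equiv per 1.1 equiv of 9), Pd2(dba)3 (2.5 mol %), MeO-MOP (11 mol %, the enantiomer that delivers 10), THF, 0 °C to rt
Reagents that add atoms: none
Why: Proposed new method: this is an enantiotopic-group-selective Negishi coupling in which the acetyl anion equivalent 9 (C6, a carbonyl carbon used as a nucleophile) is joined to C5, itself a former carbonyl carbon, so two normally electrophilic carbons are bonded and the dissonant C3/C6 1,4-dioxygen pattern is created; oxidative addition of the bulky monophosphine–Pd(0) into one of the two enantiotopic C–OTf bonds flanking the prochiral centre is irreversible, stereodetermining and independent of the nucleophile, which fixes C4 as S, while the minor enantiomer still carries the favoured triflate and is drained into the bis-coupled by-product so that ee rises with conversion; the closest known reaction types are the Pd/MOP-catalysed desymmetrising Suzuki coupling of bis(enol triflates) of 2,2-disubstituted 1,3-diketones and the routine Negishi or Stille coupling of 1-alkoxyvinyl metals with enol triflates.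

Step 6
Reactants: 10 ethoxydiene; 11 (E)-2-methylbut-2-enal (tiglaldehyde)
Product: 13 [(1S,5R,6S)-5-formyl-1,5,6-trimethyl-8-oxo-2-(triflyloxy)-1,4,5,6,7,8-hexahydronaphthalen-1-yl]methyl 3-(4-acetoxyphenyl)propanoate, via Diels–Alder adduct 12 (not isolated)
Conditions: 11 (3 equiv), (R)-diphenylprolinol-derived B-(o-tolyl)oxazaborolidine·HNTf2 (20 mol %), CH2Cl2, −78 to −40 °C; then DDQ (1.3 equiv), pH 7 buffer, 0 °C
Reagents that add atoms: water O
Why: Normal-demand Diels–Alder reaction under cationic oxazaborolidine catalysis followed by DDQ dehydrogenation of the enol ether: the 2-ethoxy and 1-alkyl groups of the diene both send C7 to the β-carbon and C10 to the α-carbon of 11, the E geometry of 11 is transferred suprafacially so that 8-Me and 9-Me are cis and CHO is trans to 8-Me, the catalyst exposes the (2Si,3Re) face of 11 and so sets 8S,9R whichever diene face or endo/exo mode operates, and C10 is then erased when DDQ abstracts its hydride (the only position that gives an O-stabilised allyl cation, C4 having no H) and water collapses the oxocarbenium ion to the Δ5(10)-6-one.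

Step 7
Reactants: 13 enone aldehyde
Product: 14 [(1S,5R,6S)-5-ethenyl-1,5,6-trimethyl-8-oxo-2-(triflyloxy)-1,4,5,6,7,8-hexahydronaphthalen-1-yl]methyl 3-(4-acetoxyphenyl)propanoate
Conditions: Ph3PCH3Br (1.15 equiv), KHMDS (1.1 equiv), THF, −78 to 0 °C
Reagents that add atoms: methyltriphenylphosphonium bromide C[P+](c1ccccc1)(c1ccccc1)c1ccccc1.[Br-]
Why: Wittig methylenation: the ylide reacts with the aldehyde at low temperature far faster than with the hindered tetrasubstituted enone carbonyl or the esters, and the aldehyde has no α-hydrogen so C9 cannot epimerise.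

Step 8
Reactants: 14 vinyl enone
Product: 15 [(1S,5R,6S,8S)-5-ethenyl-8-hydroxy-1,5,6-trimethyl-2-(triflyloxy)-1,4,5,6,7,8-hexahydronaphthalen-1-yl]methyl 3-(4-acetoxyphenyl)propanoate
Conditions: (R)-Me-CBS (0.5 equiv), catecholborane (2 equiv), toluene, −78 to −40 °C; MeOH, pH 7 buffer
Reagents that add atoms: none
Why: Corey–Bakshi–Shibata reduction of the only ketone present (C3 is still masked as its enol triflate): boron binds the carbonyl lone pair on the C7H2 side, away from the very large tetrasubstituted alkenyl carbon C5, and hydride is delivered to the Re face to give 6S by reagent control, while catecholborane does not hydroborate the vinyl group at this temperature.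

Step 9
Reactants: 15 allylic alcohol enol triflate
Product: 17 [(1S,5R,6S,8S)-5-ethenyl-8-hydroxy-1,5,6-trimethyl-2-oxo-1,2,3,4,5,6,7,8-octahydronaphthalen-1-yl]methyl 3-(4-hydroxyphenyl)propanoate, via alkenyl pinacolboronate 16 (not isolated)
Conditions: B2pin2 (1.3 equiv), PdCl2(dppf) (5 mol %), KOAc (3 equiv), dioxane, 80 °C; then NaBO3·4H2O (6 equiv), THF–H2O, rt
Reagents that add atoms: sodium perborate [Na+].[O-]OB=O
Why: Miyaura borylation followed by perborate oxidation turns C–OTf into C–B, then the enol and then the C3 ketone without hydroxide strong enough to touch the alkyl ester; C4 has no hydrogen so the β,γ-enone can neither conjugate nor epimerise, and the perborate stage also cleaves the much more labile aryl acetate to the free phenol.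

Step 10
Reactants: 18 tetronic acid (4-hydroxyfuran-2(5H)-one)
Product: 19 4-bromofuran-2(5H)-one
Conditions: (COBr)2 (1.2 equiv), cat. DMF, CH2Cl2, 0 °C to rt
Reagents that add atoms: oxalyl bromide O=C(Br)C(=O)Br
Why: Vilsmeier–Haack-type halogenation of a vinylogous acid: O-activation of the enol by the bromoiminium salt and addition–elimination of bromide give the β-bromobutenolide.

Step 11
Reactants: 17 vinyl keto phenol; 19 4-bromofuran-2(5H)-one
Product: 21 target CNP0301014.1, via B-alkyl-9-BBN adduct 20 (not isolated)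
Conditions: 9-BBN (3.3 equiv), THF, 0 °C to rt; then 19 (1.5 equiv), PdCl2(dppf) (10 mol %), AsPh3 (10 mol %), Cs2CO3, DMF–H2O, rt to 40 °C
Reagents that add atoms: none
Why: Anti-Markovnikov hydroboration and B-alkyl Suzuki–Miyaura coupling: 9-BBN adds to the only monosubstituted alkene faster than it reduces the α-quaternary C3 ketone and ignores the tetrasubstituted alkene, the two OH groups are only borinated and are released by the aqueous base, the activated C–Br bond of 19 couples at mild temperature to close C12–C13, and no stereocentre is touched.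

## Compound list
1 | 2-methylcyclohexane-1,3-dione | CC1C(=O)CCCC1=O | starting material
2 | 2-(hydroxymethyl)-2-methylcyclohexane-1,3-dione | CC1(CO)C(=O)CCCC1=O | intermediate
3 | 3-(4-hydroxyphenyl)propanoic acid | OC(=O)CCc1ccc(O)cc1 | starting material
4 | 3-(4-acetoxyphenyl)propanoic acid | CC(=O)Oc1ccc(CCC(O)=O)cc1 | intermediate
5 | (1-methyl-2,6-dioxocyclohexyl)methyl 3-(4-acetoxyphenyl)propanoate | CC(=O)Oc1ccc(CCC(=O)OCC2(C)C(=O)CCCC2=O)cc1 | intermediate
6 | [1-methyl-2,6-bis(triflyloxy)cyclohexa-2,5-dien-1-yl]methyl 3-(4-acetoxyphenyl)propanoate (achiral) | CC(=O)Oc1ccc(CCC(=O)OCC2(C)C(OS(=O)(=O)C(F)(F)F)=CCC=C2OS(=O)(=O)C(F)(F)F)cc1 | intermediate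
7 | ethyl vinyl ether | C=COCC | starting material
8 | 1-ethoxyvinyllithium | [Li]C(=C)OCC | intermediate (not isolated)
9 | (1-ethoxyvinyl)zinc chloride | Cl[Zn]C(=C)OCC | intermediate (not isolated)
10 | (S)-[2-(1-ethoxyvinyl)-1-methyl-6-(triflyloxy)cyclohexa-2,5-dien-1-yl]methyl 3-(4-acetoxyphenyl)propanoate (C4 S) | C=C(OCC)C1=CCC=C(OS(=O)(=O)C(F)(F)F)[C@]1(C)COC(=O)CCc1ccc(OC(C)=O)cc1 | intermediate
11 | (E)-2-methylbut-2-enal (tiglaldehyde) | C/C=C(\C)C=O | starting material
12 | [(1S,4aS,5R,6S)-8-ethoxy-5-formyl-1,5,6-trimethyl-2-(triflyloxy)-1,4,4a,5,6,7-hexahydronaphthalen-1-yl]methyl 3-(4-acetoxyphenyl)propanoate (C10 epimer drawn is inconsequential) | C[C@H]1CC(OCC)=C2[C@H](CC=C(OS(=O)(=O)C(F)(F)F)[C@]2(C)COC(=O)CCc2ccc(OC(C)=O)cc2)[C@]1(C)C=O | intermediate (not isolated)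
13 | [(1S,5R,6S)-5-formyl-1,5,6-trimethyl-8-oxo-2-(triflyloxy)-1,4,5,6,7,8-hexahydronaphthalen-1-yl]methyl 3-(4-acetoxyphenyl)propanoate | C[C@H]1CC(=O)C2=C(CC=C(OS(=O)(=O)C(F)(F)F)[C@]2(C)COC(=O)CCc2ccc(OC(C)=O)cc2)[C@]1(C)C=O | intermediate
14 | [(1S,5R,6S)-5-ethenyl-1,5,6-trimethyl-8-oxo-2-(triflyloxy)-1,4,5,6,7,8-hexahydronaphthalen-1-yl]methyl 3-(4-acetoxyphenyl)propanoate | C[C@H]1CC(=O)C2=C(CC=C(OS(=O)(=O)C(F)(F)F)[C@]2(C)COC(=O)CCc2ccc(OC(C)=O)cc2)[C@]1(C)C=C | intermediate
15 | [(1S,5R,6S,8S)-5-ethenyl-8-hydroxy-1,5,6-trimethyl-2-(triflyloxy)-1,4,5,6,7,8-hexahydronaphthalen-1-yl]methyl 3-(4-acetoxyphenyl)propanoate | C[C@H]1C[C@H](O)C2=C(CC=C(OS(=O)(=O)C(F)(F)F)[C@]2(C)COC(=O)CCc2ccc(OC(C)=O)cc2)[C@]1(C)C=C | intermediate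
16 | 2-(pinacolboryl) analogue of 15 (Bpin in place of OTf at C3) | C[C@H]1C[C@H](O)C2=C(CC=C(B3OC(C)(C)C(C)(C)O3)[C@]2(C)COC(=O)CCc2ccc(OC(C)=O)cc2)[C@]1(C)C=C | intermediate (not isolated)
17 | [(1S,5R,6S,8S)-5-ethenyl-8-hydroxy-1,5,6-trimethyl-2-oxo-1,2,3,4,5,6,7,8-octahydronaphthalen-1-yl]methyl 3-(4-hydroxyphenyl)propanoate | C[C@H]1C[C@H](O)C2=C(CCC(=O)[C@]2(C)COC(=O)CCc2ccc(O)cc2)[C@]1(C)C=C | intermediate
18 | tetronic acid (4-hydroxyfuran-2(5H)-one) | OC1=CC(=O)OC1 | starting material
19 | 4-bromofuran-2(5H)-one | BrC1=CC(=O)OC1 | intermediate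
20 | C12-(9-BBN) borane of 17 with 6-O and phenol O carried as 9-BBN borinates | C[C@H]1C[C@H](OB3C4CCCC3CCC4)C2=C(CCC(=O)[C@]2(C)COC(=O)CCc2ccc(OB3C4CCCC3CCC4)cc2)[C@]1(C)CCB1C2CCCC1CCC2 | intermediate (not isolated)
21 | [(1S,5R,6S,8S)-8-hydroxy-1,5,6-trimethyl-2-oxo-5-[2-(5-oxo-2,5-dihydrofuran-3-yl)ethyl]-1,2,3,4,5,6,7,8-octahydronaphthalen-1-yl]methyl 3-(4-hydroxyphenyl)propanoate (CNP0301014.1) | C[C@H]1C[C@H](O)C2=C(CCC(=O)[C@]2(C)COC(=O)CCc2ccc(O)cc2)[C@]1(C)CCC1=CC(=O)OC1 | target

## Step count and risks
Total steps: 11.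
Longest linear sequence: 9 (steps 1, 3, 4, 5, 6, 7, 8, 9, 11).

**Step 5: the enantioselectivity of the desymmetrising coupling may be low.**
- The fallback sets out from 6 and comes back at 13.
- The same 1-ethoxyvinylzinc coupling is run with an achiral catalyst (Pd(PPh3)4, THF, rt), which is routine, and gives the racemic mono-coupled diene F1.
- C4 is then sorted out by diastereomer separation instead of desymmetrisation. In the catalyst-controlled cycloaddition and DDQ sequence of step 6, both enantiomers of the diene receive the same 8S,9R unit.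
- The (S)-half passes through 12 to 13. The (R)-half passes through the C4-epimeric cycloadduct F2 to the C4-epimeric enone aldehyde F3.
- Compound 13 is separated from this epimer by chromatography, with a 50 % ceiling.

**Step 6: a hindered diene and a hindered dienophile may react slowly, and Mukaiyama aldol or hetero-Diels–Alder side reactions are possible.**
- The fallback sets out from 10 (with 11) and comes back at 13.
- The two ring-B bonds are made one at a time by polar steps instead of a cycloaddition.
- First, a Mukaiyama–Michael addition of enol-ether carbon C7 of 10 to 11 is run with the same chiral boron Lewis acid and i-PrOH as trap, followed by aqueous work-up. It gives the open-chain keto aldehyde F4, with C8 set and C9 still epimerisable.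
- Second, TBSOTf and Et3N convert the aldehyde into its enol silane and activate the enone for an intramolecular Mukaiyama–Michael closure from C9 to C10.
- This closure has a chair-like transition state with 8-Me equatorial and CHO trans to it, and it delivers the tert-butyldimethylsilyl enol ether F5, the silicon analogue of 12.
- DDQ, used as in step 6, then gives 13.

**Step 8: reagent control opposes the expected axial-attack bias of the ring, and the ketone is hindered.**
- The fallback sets out from 14 and comes back at 17.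
- The substrate bias is accepted and then inverted. Luche reduction (NaBH4, CeCl3·7H2O, THF–MeOH, −78 °C) gives the 6-epi allylic alcohol F6.
- Mitsunobu inversion with formic acid (PPh3, DIAD, toluene, 0 °C) gives the 6S formate F7.
- Brief methanolysis (KHCO3, MeOH, 0 °C) is carried out before any Pd(0) is present. It removes the formate and the aryl acetate together and gives the 6S alcohol with free phenol F8.
- F8 is taken through the conditions of step 9 to 17.

## Further compounds
F1 | step 5 | racemic [2-(1-ethoxyvinyl)-1-methyl-6-(triflyloxy)cyclohexa-2,5-dien-1-yl]methyl 3-(4-acetoxyphenyl)propanoate | C=C(OCC)C1=CCC=C(OS(=O)(=O)C(F)(F)F)C1(C)COC(=O)CCc1ccc(OC(C)=O)cc1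
F2 | step 5 | (1R,4aR,5R,6S) C4-epimeric cycloadduct (C4 epimer of 12; C10 inconsequential) | C[C@H]1CC(OCC)=C2[C@@H](CC=C(OS(=O)(=O)C(F)(F)F)[C@@]2(C)COC(=O)CCc2ccc(OC(C)=O)cc2)[C@]1(C)C=O
F3 | step 5 | (1R,5R,6S) C4-epimeric enone aldehyde (C4 epimer of 13) | C[C@H]1CC(=O)C2=C(CC=C(OS(=O)(=O)C(F)(F)F)[C@@]2(C)COC(=O)CCc2ccc(OC(C)=O)cc2)[C@]1(C)C=O
F4 | step 6 | [(1S)-2-[(3S)-3,4-dimethyl-5-oxopentanoyl]-1-methyl-6-(triflyloxy)cyclohexa-2,5-dien-1-yl]methyl 3-(4-acetoxyphenyl)propanoate (C9 epimer mixture) | C[C@H](C(C)C=O)CC(=O)C1=CCC=C(OS(=O)(=O)C(F)(F)F)[C@]1(C)COC(=O)CCc1ccc(OC(C)=O)cc1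
F5 | step 6 | 8-(tert-butyldimethylsilyloxy) analogue of 12 (OTBS in place of OEt at C6) | C[C@H]1CC(O[Si](C)(C)C(C)(C)C)=C2[C@H](CC=C(OS(=O)(=O)C(F)(F)F)[C@]2(C)COC(=O)CCc2ccc(OC(C)=O)cc2)[C@]1(C)C=O
F6 | step 8 | (1S,5R,6S,8R) 6-epi allylic alcohol (C6 epimer of 15) | C[C@H]1C[C@@H](O)C2=C(CC=C(OS(=O)(=O)C(F)(F)F)[C@]2(C)COC(=O)CCc2ccc(OC(C)=O)cc2)[C@]1(C)C=C
F7 | step 8 | 6S formate of 15 | C[C@H]1C[C@H](OC=O)C2=C(CC=C(OS(=O)(=O)C(F)(F)F)[C@]2(C)COC(=O)CCc2ccc(OC(C)=O)cc2)[C@]1(C)C=C
F8 | step 8 | des-acetyl 15 (6S alcohol, free phenol, enol triflate intact) | C[C@H]1C[C@H](O)C2=C(CC=C(OS(=O)(=O)C(F)(F)F)[C@]2(C)COC(=O)CCc2ccc(O)cc2)[C@]1(C)C=C
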